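**Overview**

- **Cuts:** first the C3–C1' bond between pyran ring C and ring B. Next C3–B and C4–H of the chroman-3-ylboronate that remains, which leads back to a C3=C4 enol silane. Last O1–C2 and C4–C4a of ring C.
- **Enabling feature:** ring B has OH on C2' and C5' (para to each other) and OMe on C3' and C4', so it is 2,3-dimethoxy-1,4-benzoquinone in reduced form. It is bonded to C3 of ring C, directly beside the oxygen-bearing C4, so C3 can react as a flat radical that the quinone traps opposite the C4 substituent.
- **Forward order:** ring A is bought as 4-methoxyresorcinol. Ring C is built on it by acylation and phenoxide closure. Ring B is joined last as the intact quinone and turns aromatic in the coupling.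
- **Stereochemistry:** C4 (R) comes from reagent control, with IpcBH2 from (+)-α-pinene adding H to C4 of the enol silane. C3 (S) comes from substrate control, with radical capture anti to C4–OTBS, which gives the 3,4-trans target.

Key step: step 6

Abbreviations: TBS = tert-butyldimethylsilyl, TBSO = tert-butyldimethylsilyloxy, Ipc = isopinocampheyl. Isoflavan numbering is used (O1, C2, C3, C4, C4a to C8a; ring B primed).

Assumption: toward IpcBH2 the C3=C4 enol silane is taken to behave like 1-phenylcyclopentene, with OTBS in the place of phenyl and C4a in the place of the ring CH2; the reagent from (+)-α-pinene then gives 4R, the sense is to be confirmed on an oxidised aliquot by MTPA ester analysis, and the reagent from (−)-α-pinene is taken if it proves reversed.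

**Route**

Step 1
Reactants: 1 4-methoxybenzene-1,3-diol; 2 3-chloropropanoic acid
Product: 3 3-chloro-1-(2,4-dihydroxy-5-methoxyphenyl)propan-1-one
Conditions: CF3SO3H (neat), 80 °C; poured onto ice, EtOAc
Reagents that add atoms: none
Why: Friedel–Crafts acylation in triflic acid, the standard entry to 3-chloropropiophenones of resorcinols, should go to C6 of 1, the only position ortho to one OH and para to the other without lying between them, and the alkyl chloride and the methyl ether tolerate the short heating.

Step 2
Reactants: 3 3-chloro-1-(2,4-dihydroxy-5-methoxyphenyl)propan-1-one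
Product: 5 7-hydroxy-6-methoxychroman-4-one, via aryl vinyl ketone 4 (not isolated)
Conditions: 2 M aq NaOH, N2, 0 °C to rt; then 2 M HCl to pH 4
Reagents that add atoms: none
Why: Base-induced loss of HCl (E1cB) gives enone 4, to which the neighbouring phenoxide adds in a 6-endo-trig oxa-Michael reaction, the usual second half of the chroman-4-one synthesis, while the other phenol is too far away to compete.

Step 3
Reactants: 5 7-hydroxy-6-methoxychroman-4-one
Product: 7 4,7-bis(tert-butyldimethylsilyloxy)-6-methoxy-2H-chromene, via phenol silyl ether 6 (not isolated)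
Conditions: TBSOTf (2.5 equiv), Et3N (4 equiv), CH2Cl2, 0 °C to rt; cold aq NaHCO3; Et3N-deactivated silica
Reagents that add atoms: tert-butyldimethylsilyl trifluoromethanesulfonate, TBSOTf, CC(C)(C)[Si](C)(C)OS(=O)(=O)C(F)(F)F
Why: Silyl triflate and amine silylate the phenol at once and then turn the ketone into its enol silane by soft enolisation, which can only run toward C3 because C4a carries no hydrogen, so a single C3=C4 olefin results.

Step 4
Reactants: 7 4,7-bis(TBSO)-6-methoxy-2H-chromene
Product: 9 diethyl [(3S,4R)-4,7-bis(TBSO)-6-methoxychroman-3-yl]boronate, via chromanyl(isopinocampheyl)borane 8 (not isolated)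
Conditions: (IpcBH2)2·TMEDA [from (+)-α-pinene], BF3·OEt2, Et2O, rt, TMEDA·2BF3 filtered off; 7, Et2O, −25 °C; then CH3CHO (excess), 0 °C to rt; volatiles removed in vacuo
Reagents that add atoms: monoisopinocampheylborane, IpcBH2, freed from its TMEDA adduct, C[C@H]1[C@H](B)C[C@@H]2C[C@H]1C2(C)C; acetaldehyde, CC=O
Why: Asymmetric hydroboration with monoisopinocampheylborane, the reagent of choice for trisubstituted aryl-conjugated cycloalkenes: the enol oxygen and the substitution pattern both send boron to C3, H and B add syn on the face chosen by the pinanyl group so that C4 becomes R and boron lies trans to OTBS (3S), and acetaldehyde then takes up the B–H and expels α-pinene to leave the diethyl boronate under neutral conditions.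

Step 5
Reactants: 9 diethyl [(3S,4R)-4,7-bis(TBSO)-6-methoxychroman-3-yl]boronate
Product: 10 2-[(3S,4R)-4,7-bis(TBSO)-6-methoxychroman-3-yl]-1,3,2-benzodioxaborole (catechol boronate, B trans to OTBS)
Conditions: catechol (1.0 equiv), CH2Cl2, rt; EtOH stripped in vacuo (toluene chase); crude kept under Ar
Reagents that add atoms: catechol, Oc1ccccc1O
Why: Transesterification of a boronic ester, in which the chelating diol displaces two molecules of ethanol that are pumped off, runs under neutral conditions that avoid 1,2-elimination of boron with either β-oxygen and leave both stereocentres untouched, and exactly one equivalent is used because free catechol would later quench the radical chain.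

Step 6
Reactants: 10 catechol boronate; 11 2,3-dimethoxy-1,4-benzoquinone
Product: 13 (3S,4R)-trans-4,7-bis(TBSO)-3-(2,5-dihydroxy-3,4-dimethoxyphenyl)-6-methoxychroman, via aryl borate 12 (not isolated)
Conditions: 11 (3 equiv, ca. 0.5 M), DMPU (1 equiv), CH2Cl2, slow admission of air, rt; then aq Na2S2O4, EtOAc
Reagents that add atoms: none
Why: Proposed new method: adventitious O2 oxidises a little of 10 to oxygen-centred radicals, homolytic substitution at boron by such a radical liberates the planar, nucleophilic chroman-3-yl radical, this bonds to the unsubstituted C5 of 11, and the adduct radical, whose spin sits largely on oxygen, substitutes at the boron of a fresh molecule of 10, which passes the chain on and leaves a boron dienolate that tautomerises to aryl borate 12 (hydrolysed on work-up) with the gain of aromaticity in ring B as driving force. The nearest precedent is the air-started chain reaction in which trialkylboranes or B-alkylcatecholboranes deliver simple primary and secondary alkyl radicals to p-benzoquinones and give 2-alkylhydroquinones, which has not been shown for a radical flanked by a silyloxy-bearing benzylic carbon and an aryloxymethylene group, nor for a 2,3-dialkoxyquinone. No ring closes: only the C3–C1' bond forms, and the six-membered quinone ring enters intact. The new stereocentre C3 is controlled by C4, whose bulky OTBS group is pushed pseudoaxial on the half-chair of ring C by peri strain with H5 and so shields one face of the radical, so the quinone bonds on the other face and the 3,4-trans (3S) product results from either C3 epimer of the boronate. The step needs bonding to carbon rather than oxygen of the quinone, which the secondary (not tertiary) radical and the free C5=C6 edge secure, and the symmetry of 11 makes C5 and C6 equivalent so that no regioisomer can arise. It also needs trapping to outrun β-scission of the C2–O1 bond and hydrogen transfer from phenols, which the high quinone concentration, the poor overlap of the radical orbital with the endocyclic C2–O1 bond and the absence of free catechol secure, while the neutral medium spares the acid-labile C4–O bond and both silyl ethers.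

Step 7
Reactants: 13 (3S,4R)-trans-4,7-bis(TBSO)-3-(2,5-dihydroxy-3,4-dimethoxyphenyl)-6-methoxychroman
Product: 15 (3S,4R)-trans-3-(2,5-dihydroxy-3,4-dimethoxyphenyl)-6-methoxychroman-4,7-diol (7,2',5'-trihydroxy-6,3',4'-trimethoxyisoflavan-4-ol), via C4 monosilyl ether 14 (not isolated)
Conditions: TBAF (3 equiv), AcOH (3 equiv), degassed THF, Ar, 0 °C to rt; pH 7 phosphate buffer/sodium ascorbate work-up; reversed phase or Et3N-deactivated silica
Reagents that add atoms: none
Why: Fluoride-induced cleavage of silyl ethers, buffered with acetic acid so that both phenoxides (autoxidation) and strong acid (ionisation of the para-oxygenated benzylic C4–O bond) are avoided, removes the aryl ether first and the secondary ether second without touching any bond to C3 or C4.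

**Compound list**

1 | 4-methoxybenzene-1,3-diol | COc1ccc(O)cc1O | starting material
2 | 3-chloropropanoic acid | OC(=O)CCCl | starting material
3 | 3-chloro-1-(2,4-dihydroxy-5-methoxyphenyl)propan-1-one | COc1cc(C(=O)CCCl)c(O)cc1O | intermediate
4 | 1-(2,4-dihydroxy-5-methoxyphenyl)prop-2-en-1-one | COc1cc(C(=O)C=C)c(O)cc1O | intermediate
5 | 7-hydroxy-6-methoxychroman-4-one | COc1cc2c(cc1O)OCCC2=O | intermediate
6 | 7-(tert-butyldimethylsilyloxy)-6-methoxychroman-4-one | COc1cc2c(cc1O[Si](C)(C)C(C)(C)C)OCCC2=O | intermediate
7 | 4,7-bis(tert-butyldimethylsilyloxy)-6-methoxy-2H-chromene | COc1cc2c(cc1O[Si](C)(C)C(C)(C)C)OCC=C2O[Si](C)(C)C(C)(C)C | intermediate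
8 | [(3S,4R)-4,7-bis(TBSO)-6-methoxychroman-3-yl](isopinocampheyl)borane, B–H retained, B trans to OTBS | COc1cc2c(cc1O[Si](C)(C)C(C)(C)C)OC[C@H](B[C@@H]1C[C@@H]3C[C@H]([C@H]1C)C3(C)C)[C@H]2O[Si](C)(C)C(C)(C)C | intermediate
9 | diethyl [(3S,4R)-4,7-bis(TBSO)-6-methoxychroman-3-yl]boronate | COc1cc2c(cc1O[Si](C)(C)C(C)(C)C)OC[C@H](B(OCC)OCC)[C@H]2O[Si](C)(C)C(C)(C)C | intermediate
10 | 2-[(3S,4R)-4,7-bis(TBSO)-6-methoxychroman-3-yl]-1,3,2-benzodioxaborole | COc1cc2c(cc1O[Si](C)(C)C(C)(C)C)OC[C@H](B1Oc3ccccc3O1)[C@H]2O[Si](C)(C)C(C)(C)C | intermediate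
11 | 2,3-dimethoxy-1,4-benzoquinone | COC1=C(OC)C(=O)C=CC1=O | starting material
12 | compound 13 carrying a 1,3,2-benzodioxaborol-2-yl group on the 5'-oxygen (2'-OH free) | COc1cc2c(cc1O[Si](C)(C)C(C)(C)C)OC[C@H](c1cc(OB3Oc4ccccc4O3)c(OC)c(OC)c1O)[C@H]2O[Si](C)(C)C(C)(C)C | intermediate
13 | (3S,4R)-trans-4,7-bis(TBSO)-3-(2,5-dihydroxy-3,4-dimethoxyphenyl)-6-methoxychroman | COc1cc2c(cc1O[Si](C)(C)C(C)(C)C)OC[C@H](c1cc(O)c(OC)c(OC)c1O)[C@H]2O[Si](C)(C)C(C)(C)C | intermediate
14 | (3S,4R)-trans-4-(TBSO)-3-(2,5-dihydroxy-3,4-dimethoxyphenyl)-6-methoxychroman-7-ol | COc1cc2c(cc1O)OC[C@H](c1cc(O)c(OC)c(OC)c1O)[C@H]2O[Si](C)(C)C(C)(C)C | intermediate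
15 | (3S,4R)-trans-3-(2,5-dihydroxy-3,4-dimethoxyphenyl)-6-methoxychroman-4,7-diol | COc1cc2c(cc1O)OC[C@H](c1cc(O)c(OC)c(OC)c1O)[C@H]2O | target

Total step count: 7. Longest linear sequence: 7 steps (1 to 15).

**Steps most likely to fail**

**Step 6 (radical coupling).**
- What may go wrong: the chain may die early because the phenolic products quench radicals. The C3 radical may be reduced, or may open ring C by β-scission, before it is trapped. It may bond to a quinone oxygen. The facial selectivity may be poor.
- Approach of the fallback: it uses known polar chemistry and makes the 3,4-trans relation by a syn hydroboration instead of a radical capture. It sets out from enol silane 7 and quinone 11 and returns to the route at target 15.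
- Sequence: a Mukaiyama–Michael addition of 7 to 11 (catalytic TBSOTf, CH2Cl2, −78 °C, quenched with Et3N) transfers the enol silyl group to the quinone oxygen with aromatisation. It should give 7-(TBSO)-3-[5-(TBSO)-2-hydroxy-3,4-dimethoxyphenyl]-6-methoxychroman-4-one F1. Silylation of the last phenol (TBSCl, imidazole, DMF) gives the tris-silyl isoflavanone F2. NaBH4 (MeOH–THF, 0 °C) gives the tris-silyl isoflavan-4-ol F3 as a stereoisomer mixture. The mixture is of no consequence, since MsCl/Et3N (CH2Cl2, 0 °C to rt) removes the C4 oxygen and gives the tris-silyl isoflav-3-ene F4. This olefin belongs to the 1-arylcycloalkene class for which IpcBH2 is best established. The reagent from (+)-α-pinene (Et2O, −25 to 0 °C) places boron on C4 and hydrogen on C3 from the same face to give the (3S,4R)-chroman-4-yl(isopinocampheyl)borane F5. Oxidation with retention (30% H2O2, pH 7 phosphate buffer, THF, 0 °C) gives the (3S,4R)-trans tris-silyl isoflavan-4-ol F6. Its three silyl ethers are removed under the conditions of step 7 to reach 15.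

**Step 4 (asymmetric hydroboration).**
- What may go wrong: the hindered enol silane may react so slowly that the reagent redistributes. Face selection may be weak because OTBS takes the place of the aryl group of the model olefins. Boron may be lost together with a β-oxygen by elimination.
- Approach of the fallback: C4 is set by catalytic hydride delivery and boron is brought in afterwards by a radical borylation. It sets out from 7 and returns at 10.
- Sequence: NBS (THF, −78 to 0 °C) converts 7 into 3-bromo-7-(TBSO)-6-methoxychroman-4-one F7. Asymmetric transfer hydrogenation with dynamic kinetic resolution, a known route from cyclic α-halo aryl ketones to cis-halohydrins, is run with RuCl[(R,R)-TsDPEN](p-cymene) in HCO2H/Et3N at rt. It should give (3R,4S)-cis-3-bromo-7-(TBSO)-6-methoxychroman-4-ol F8. This has the C4 geometry of 10; the descriptor changes only because bromine raises the rank of C3. TBSOTf/2,6-lutidine (CH2Cl2, −78 to 0 °C) gives (3R,4S)-cis-3-bromo-4,7-bis(TBSO)-6-methoxychroman F9. Photoinduced radical borylation with bis(catecholato)diboron (catalytic 4-phenylpyridine, DMA, blue light) passes through the same planar C3 radical, is captured anti to OTBS, and delivers 10.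

**Step 7 (double desilylation).**
- What may go wrong: the hydroquinone may autoxidise in the basic fluoride medium. The secondary benzylic silyl ether may leave slowly. Forcing may bring ionisation at C4, followed by ring closure through the 2'-oxygen or by loss of water.
- Approach of the fallback: ring B is masked as the quinone while the silyl groups are removed. It sets out from 13 and returns at 15.
- Sequence: Ag2O (Et2O, Na2SO4, rt) oxidises 13 to 5-[(3S,4R)-4,7-bis(TBSO)-6-methoxychroman-3-yl]-2,3-dimethoxy-1,4-benzoquinone F10. This has neither an oxidisable hydroquinone nor a 2'-OH nucleophile. Et3N·3HF (MeCN, rt) gives 5-[(3S,4R)-4,7-dihydroxy-6-methoxychroman-3-yl]-2,3-dimethoxy-1,4-benzoquinone F11. A two-phase reduction with Na2S2O4 (EtOAc/pH 7 buffer, Ar) as the very last operation gives 15.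

**Further compounds**

F1 | step 6 | 7-(TBSO)-3-[5-(TBSO)-2-hydroxy-3,4-dimethoxyphenyl]-6-methoxychroman-4-one (racemic) | COc1cc2c(cc1O[Si](C)(C)C(C)(C)C)OCC(c1cc(O[Si](C)(C)C(C)(C)C)c(OC)c(OC)c1O)C2=O
F2 | step 6 | 7-(TBSO)-3-[2,5-bis(TBSO)-3,4-dimethoxyphenyl]-6-methoxychroman-4-one (racemic) | COc1cc2c(cc1O[Si](C)(C)C(C)(C)C)OCC(c1cc(O[Si](C)(C)C(C)(C)C)c(OC)c(OC)c1O[Si](C)(C)C(C)(C)C)C2=O
F3 | step 6 | 7-(TBSO)-3-[2,5-bis(TBSO)-3,4-dimethoxyphenyl]-6-methoxychroman-4-ol (stereoisomer mixture) | COc1cc2c(cc1O[Si](C)(C)C(C)(C)C)OCC(c1cc(O[Si](C)(C)C(C)(C)C)c(OC)c(OC)c1O[Si](C)(C)C(C)(C)C)C2O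
F4 | step 6 | 7-(TBSO)-3-[2,5-bis(TBSO)-3,4-dimethoxyphenyl]-6-methoxy-2H-chromene | COc1cc2c(cc1O[Si](C)(C)C(C)(C)C)OCC(c1cc(O[Si](C)(C)C(C)(C)C)c(OC)c(OC)c1O[Si](C)(C)C(C)(C)C)=C2
F5 | step 6 | {(3S,4R)-7-(TBSO)-3-[2,5-bis(TBSO)-3,4-dimethoxyphenyl]-6-methoxychroman-4-yl}(isopinocampheyl)borane | COc1cc2c(cc1O[Si](C)(C)C(C)(C)C)OC[C@H](c1cc(O[Si](C)(C)C(C)(C)C)c(OC)c(OC)c1O[Si](C)(C)C(C)(C)C)[C@H]2B[C@@H]1C[C@@H]3C[C@H]([C@H]1C)C3(C)C
F6 | step 6 | (3S,4R)-trans-7-(TBSO)-3-[2,5-bis(TBSO)-3,4-dimethoxyphenyl]-6-methoxychroman-4-ol | COc1cc2c(cc1O[Si](C)(C)C(C)(C)C)OC[C@H](c1cc(O[Si](C)(C)C(C)(C)C)c(OC)c(OC)c1O[Si](C)(C)C(C)(C)C)[C@H]2O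
F7 | step 4 | 3-bromo-7-(TBSO)-6-methoxychroman-4-one (racemic, labile at C3) | COc1cc2c(cc1O[Si](C)(C)C(C)(C)C)OCC(Br)C2=O
F8 | step 4 | (3R,4S)-cis-3-bromo-7-(TBSO)-6-methoxychroman-4-ol | COc1cc2c(cc1O[Si](C)(C)C(C)(C)C)OC[C@@H](Br)[C@H]2O
F9 | step 4 | (3R,4S)-cis-3-bromo-4,7-bis(TBSO)-6-methoxychroman | COc1cc2c(cc1O[Si](C)(C)C(C)(C)C)OC[C@@H](Br)[C@H]2O[Si](C)(C)C(C)(C)C
F10 | step 7 | 5-[(3S,4R)-4,7-bis(TBSO)-6-methoxychroman-3-yl]-2,3-dimethoxy-1,4-benzoquinone | COc1cc2c(cc1O[Si](C)(C)C(C)(C)C)OC[C@H](C1=CC(=O)C(OC)=C(OC)C1=O)[C@H]2O[Si](C)(C)C(C)(C)C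
F11 | step 7 | 5-[(3S,4R)-4,7-dihydroxy-6-methoxychroman-3-yl]-2,3-dimethoxy-1,4-benzoquinone | COc1cc2c(cc1O)OC[C@H](C1=CC(=O)C(OC)=C(OC)C1=O)[C@H]2O
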